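**Retrosynthetic overview**
1. Core numbering: C1 (geranyl bridgehead), C2–C3–C4 (dione bridge), C5 (prenyl bridgehead), C6 (CMe2), C7 (CH-prenyl), C8 (CH2), C9 (bridging C=O). The catechol aroyl group is removed from C3 last, by C3 lithiation/aroylation of the C4 methyl enol ether, which leaves a bicyclo[3.3.1]non-3-ene-2,9-dione.
2. The plan rests on one feature: C9, C5, C6 and C7 form a hidden 3,3-dimethylcyclobutanone. Cutting C1–C9 and C7–C8 restores the C9–C7 bond of that four-membered ring. It also frees a 1,1-disubstituted alkene C1=C8 that hangs from C5 through C4(OMe)=C3H–C2(=O).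
3. Side chain: the C4–OMe bond comes from methanol addition to an ynone, which leaves no doubt about regiochemistry. C3–C2 comes from an acyl Sonogashira coupling with 2-geranylacryloyl chloride, and C5–C4 from ethynylation of the cyclobutanone enolate anti to the C7 prenyl group.
4. Chirality: a C2-symmetric trans-2,4-diprenyl-3,3-dimethylcyclobutanone is made by double RAMP-hydrazone alkylation. Its two α-hydrogens are equivalent, so one enolate enantiomer results and C7 steers the quaternary centre C5.
5. Ring order: the four-membered ring forms first (keteniminium [2+2] with isobutene). Both six-membered rings, A (C1, C2, C3, C4, C5, C9) and B (C1, C8, C7, C6, C5, C9), then form together in the rhodium step.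

Key step: step 13

Assumption: the target is one 3-aroyl-2,4,9-trione whose enol tautomers interconvert, and the tautomer of the given SMILES is drawn. Labels C1–C9 are core atoms; plain numbers are compounds.

**Step 1**
Reactants: 1 N,N-dimethylacetamide; 2 isobutene
Product: 5 3,3-dimethylcyclobutan-1-one, via keteniminium triflate 3 (not isolated), via cyclobutaniminium triflate 4 (not isolated)
Conditions: Tf2O, 2,4,6-collidine, 2 (excess), ClCH2CH2Cl, sealed vessel, 0 → 80 °C; then H2O, reflux
Reagents that add atoms: water, O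
Why: Keteniminium–olefin [2+2] cycloaddition (Ghosez type): the electrophilic central carbon of 3 bonds to the CH2 end of isobutene, the tertiary cation closes on the former acetyl carbon so that the gem-dimethyl carbon lies opposite the carbonyl group, and water hydrolyses 4.

**Step 2**
Reactants: 5 3,3-dimethylcyclobutan-1-one; 6 (R)-1-amino-2-(methoxymethyl)pyrrolidine (RAMP)
Product: 7 (2R)-N-(3,3-dimethylcyclobutylidene)-2-(methoxymethyl)pyrrolidin-1-amine
Conditions: Et2O, 4 Å molecular sieves, rt
Reagents that add atoms: none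
Why: Hydrazone condensation of an unhindered strained ketone (first stage of the Enders SAMP/RAMP method), which brings in the only external source of chirality.

**Step 3**
Reactants: 7 RAMP hydrazone; 8 prenyl bromide
Product: 10 (2R)-N-[(2S)-3,3-dimethyl-2-(3-methylbut-2-en-1-yl)cyclobutylidene]-2-(methoxymethyl)pyrrolidin-1-amine, via lithium azaenolate 9 (not isolated)
Conditions: LDA, THF, 0 °C; then 8, −95 → −78 °C
Reagents that add atoms: none
Why: Enders RAMP-hydrazone α-alkylation: the methoxy-chelated azaenolate 9 is alkylated on its open face, and the known sense for cyclic ketones (SAMP gives R and RAMP gives S where the ring carbon outranks the new chain) sets the S centre.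

**Step 4**
Reactants: 10 monoprenyl hydrazone; 8 prenyl bromide
Product: 12 (2R)-N-[(2S,4S)-3,3-dimethyl-2,4-bis(3-methylbut-2-en-1-yl)cyclobutylidene]-2-(methoxymethyl)pyrrolidin-1-amine, via lithium azaenolate 11 (not isolated)
Conditions: LDA, THF, 0 °C; then 8, −95 → −78 °C
Reagents that add atoms: none
Why: Second RAMP-hydrazone alkylation at the remaining CH2 group (α,α′-bisalkylation towards a C2-symmetric ketone): the auxiliary again calls for S and the first prenyl group shields its own face, so both controls point to the trans isomer.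

**Step 5**
Reactants: 12 diprenyl hydrazone
Product: 13 (2S,4S)-3,3-dimethyl-2,4-bis(3-methylbut-2-en-1-yl)cyclobutan-1-one (trans, C2-symmetric)
Conditions: sat. aq. oxalic acid, Et2O, rt
Reagents that add atoms: water, O
Why: Two-phase oxalic acid hydrolysis of the hydrazone, a cleavage known to spare α-stereocentres and, unlike ozonolysis, the trisubstituted alkenes; any cis (meso) ketone is removed here by chromatography because it would lower the enantiomeric purity in step 6.

**Step 6**
Reactants: 13 C2-symmetric ketone; 14 1-[(trimethylsilyl)ethynyl]-1,2-benziodoxol-3(1H)-one (TMS-EBX)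
Product: 17 (2S,4S)-2-ethynyl-3,3-dimethyl-2,4-bis(3-methylbut-2-en-1-yl)cyclobutan-1-one (the two prenyl groups cis), via lithium enolate 15 (not isolated), via ethynylbenziodoxolone 16 (not isolated)
Conditions: LDA (1.1 equiv), THF, −78 → 0 °C; cannulated into 14/TBAF, THF, −78 °C → −20 °C
Reagents that add atoms: none
Why: Electrophilic ethynylation of a fully substituted ketone enolate with an ethynylbenziodoxolone (conjugate attack on the iodine-bound alkyne, loss of 2-iodobenzoate, 1,2-hydrogen shift of the alkylidene carbene): the two α-hydrogens of 13 are homotopic, so irreversible deprotonation gives one enantiomer of 15, and the slim reagent reaches C5 on the face away from the C7 prenyl group, which sets the quaternary centre.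

**Step 7**
Reactants: 18 triethyl phosphonoacetate; 19 geranyl bromide
Product: 21 ethyl (4E)-2-(diethoxyphosphoryl)-5,9-dimethyldeca-4,8-dienoate (racemic), via sodium phosphonoacetate enolate 20 (not isolated)
Conditions: NaH, THF, 0 °C; then 19, 0 °C → rt
Reagents that add atoms: none
Why: SN2 alkylation of the stabilised phosphonoacetate anion by a primary allylic bromide, which keeps the E alkene and gives no allylic transposition.

**Step 8**
Reactants: 21 alkylated phosphonoacetate
Product: 22 ethyl (4E)-5,9-dimethyl-2-methylidenedeca-4,8-dienoate (ethyl 2-geranylacrylate)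
Conditions: aq. HCHO (37 %), K2CO3, THF, rt → 40 °C
Reagents that add atoms: formaldehyde, C=O
Why: Horner–Wadsworth–Emmons olefination with formaldehyde, the standard way from an α-alkyl phosphonoacetate to a 2-alkylacrylate, builds the C1=C8 alkene.

**Step 9**
Reactants: 22 ethyl 2-geranylacrylate
Product: 23 (4E)-5,9-dimethyl-2-methylidenedeca-4,8-dienoic acid
Conditions: LiOH, THF/H2O, rt; then 1 M HCl, 0 °C
Reagents that add atoms: lithium hydroxide, [Li+].[OH-]
Why: Saponification of an unhindered ethyl ester; an α-substituted acrylate is a poor acceptor for hydroxide, so the methylene group should survive.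

**Step 10**
Reactants: 23 2-geranylacrylic acid
Product: 24 (4E)-5,9-dimethyl-2-methylidenedeca-4,8-dienoyl chloride
Conditions: 1-chloro-N,N,2-trimethylprop-1-en-1-amine, CH2Cl2, 0 °C → rt; used crude
Reagents that add atoms: 1-chloro-N,N,2-trimethylprop-1-en-1-amine, CC(C)=C(Cl)N(C)C
Why: Acid chloride formation with an α-chloroenamine under neutral conditions, so that no hydrogen chloride is free to add to the trisubstituted alkenes.

**Step 11**
Reactants: 17 ethynyl ketone; 24 2-geranylacryloyl chloride
Product: 25 (2R,4S)-2-[(6E)-7,11-dimethyl-4-methylidene-3-oxododeca-6,10-dien-1-yn-1-yl]-3,3-dimethyl-2,4-bis(3-methylbut-2-en-1-yl)cyclobutan-1-one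
Conditions: PdCl2(PPh3)2 (2 mol %), CuI (4 mol %), Et3N (1.2 equiv), THF, degassed, rt
Reagents that add atoms: none
Why: Acyl Sonogashira coupling (copper acetylide meets an acylpalladium chloride), which forms C3–C2 at room temperature in a medium too weakly basic to enolise C7 or attack C9, and 24 has no α-hydrogen from which a ketene could form.

**Step 12**
Reactants: 25 enynone
Product: 26 (2R,4S)-2-[(1E,6E)-1-methoxy-7,11-dimethyl-4-methylidene-3-oxododeca-1,6,10-trien-1-yl]-3,3-dimethyl-2,4-bis(3-methylbut-2-en-1-yl)cyclobutan-1-one (C5 and C2 cis on C3=C4, which is E by the sequence rule)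
Conditions: MeOH (1.5 equiv), PBu3 (10 mol %), toluene, rt → 40 °C
Reagents that add atoms: methanol, CO
Why: Phosphine-catalysed oxa-Michael addition of methanol to an ynone (the phosphine generates a methoxide ion pair): attack at C4, the β-carbon of the alkyne, fixes the place of the methoxy group and gives a vinylogous ester that does not revert, whereas addition to the 1,1-disubstituted enone is reversible and is starved by the small amount of methanol, and the same reversibility lets the enol ether settle as the E isomer with the methoxy group beside H3.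

**Step 13**
Reactants: 26 cyclobutanone with tethered methylene ketone
Product: 27 (1S,5R,7R)-1-[(2E)-3,7-dimethylocta-2,6-dien-1-yl]-4-methoxy-6,6-dimethyl-5,7-bis(3-methylbut-2-en-1-yl)bicyclo[3.3.1]non-3-ene-2,9-dione
Conditions: [Rh(C2H4)2Cl]2 (5 mol %), P(3,5-(CF3)2C6H3)3 (20 mol %), BHT (10 mol %), 1,4-dioxane (0.02 M), Ar, sealed tube, 130 °C
Reagents that add atoms: none
Why: Proposed new method: monovalent rhodium, held by the C1=C8 olefin, should add oxidatively to the strained C9–C7 bond to give a trivalent rhodacyclopentanone (Rh, C9, C5, C6, C7), the olefin then inserts into the Rh–acyl bond so that C9 bonds to C1, the resulting C8–Rh alkyl cannot undergo β-hydride elimination because its only β-carbon C1 is fully substituted, and C7–C8 reductive elimination with retention at C7 releases 27, which has the same molecular formula as 26. The closest known reaction type is the rhodium-catalysed intramolecular alkene carboacylation (cut and sew) of cyclobutanones that carry a 1,1-disubstituted olefin on ring carbon 3 and give bridged ketones; new here are the tether on the α-carbon, the enone character of the olefin and a cleaved bond that ends at a secondary carbon. Ring A (C1, C2, C3, C4, C5, C9) closes by 6-exo migratory insertion, possible only from the E enol ether, and ring B (C1, C8, C7, C6, C5, C9) closes by reductive elimination from the seven-membered rhodacycle, a net two-carbon enlargement of the four-membered ring. The one new stereocentre, C1, is dictated by C5, since the bridge C2–C3–C4 can span C1 and C5 of ring B only in a cis-diaxial way, while C5 is untouched and C7 is retained, so that the cis prenyl groups of 26 become the equatorial C7 prenyl group of 27. The step needs cleavage of C9–C7 and not C9–C5, secured because the latter would place rhodium on the fully substituted C5, and acyl transfer to C1 and not C8, secured by 6-exo over 7-endo closure (the latter would give a bicyclo[3.2.2]nonane) although the polarity of the enone pulls the other way. The aminopyridine co-catalyst usual for such reactions is left out because it would displace the C4 methoxy group, add to the enone and epimerise C7 through an enamine, and the decarbonylation it is meant to suppress would here require migration of the quaternary C5 to rhodium.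

**Step 14**
Reactants: 28 3,4-dihydroxybenzoic acid
Product: 29 tert-butyldimethylsilyl 3,4-bis[(tert-butyldimethylsilyl)oxy]benzoate
Conditions: TBSCl (3.5 equiv), imidazole, DMF, rt
Reagents that add atoms: tert-butyldimethylsilyl chloride, CC(C)(C)[Si](C)(C)Cl
Why: Imidazole-promoted exhaustive silylation of both phenols and the acid; the silyl ester is the handle for step 15.

**Step 15**
Reactants: 29 tris-silyl compound
Product: 30 3,4-bis[(tert-butyldimethylsilyl)oxy]benzoyl chloride
Conditions: (COCl)2, DMF (cat.), CH2Cl2, 0 °C → rt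
Reagents that add atoms: oxalyl chloride, O=C(Cl)C(=O)Cl
Why: Conversion of a silyl ester into the acid chloride by oxalyl chloride and catalytic DMF (Vilsmeier-type activation), which runs without free acid and leaves the aryl silyl ethers in place.

**Step 16**
Reactants: 27 bicyclic enol ether; 30 aroyl chloride
Product: 32 (1R,5R,7R)-3-{3,4-bis[(tert-butyldimethylsilyl)oxy]benzoyl}-1-[(2E)-3,7-dimethylocta-2,6-dien-1-yl]-4-methoxy-6,6-dimethyl-5,7-bis(3-methylbut-2-en-1-yl)bicyclo[3.3.1]non-3-ene-2,9-dione (same spatial arrangement as 27; the C1 descriptor changes by priority only), via C3-lithio enol ether 31 (not isolated)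
Conditions: LTMP, THF, −78 °C; then 30, −78 → −40 °C
Reagents that add atoms: none
Why: Vinylic lithiation of a β-methoxy enone at C3 followed by acylation, known on bicyclo[3.3.1]nonane enol ethers of this family; 27 has no other acidic hydrogen because C1 and C5 are quaternary.

**Step 17**
Reactants: 32 C3-aroyl enol ether
Product: 33 (1S,5S,7R)-3-{3,4-bis[(tert-butyldimethylsilyl)oxy]benzoyl}-1-[(2E)-3,7-dimethylocta-2,6-dien-1-yl]-2-hydroxy-6,6-dimethyl-5,7-bis(3-methylbut-2-en-1-yl)bicyclo[3.3.1]non-2-ene-4,9-dione
Conditions: LiCl, dry DMSO, Ar, 120 °C; aqueous work-up at pH 4–5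
Reagents that add atoms: none
Why: Nucleophilic demethylation (SN2 attack of chloride on the methyl group, Krapcho-type conditions) of a vinylogous ester whose enolate is a better leaving group thanks to the C3 aroyl group; in a dry medium chloride attack on silicon is reversible, so the aryl silyl ethers should persist.

**Step 18**
Reactants: 33 bis-silyl ether
Product: 34 target, (1S,5S,7R)-3-(3,4-dihydroxybenzoyl)-1-[(2E)-3,7-dimethylocta-2,6-dien-1-yl]-2-hydroxy-6,6-dimethyl-5,7-bis(3-methylbut-2-en-1-yl)bicyclo[3.3.1]non-2-ene-4,9-dione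
Conditions: Et3N·3HF, THF, Ar, 0 °C → rt
Reagents that add atoms: none
Why: Fluoride cleavage of the two aryl silyl ethers under nearly neutral conditions, chosen because acid would cyclise the enol onto a prenyl group and base in air would oxidise the catechol.

**Compound list**
1 | N,N-dimethylacetamide | CC(=O)N(C)C | starting material
2 | isobutene | C=C(C)C | starting material
3 | N,N-dimethylketeniminium triflate | C=C=[N+](C)C.[O-]S(=O)(=O)C(F)(F)F | intermediate
4 | N-(3,3-dimethylcyclobutylidene)-N-methylmethanaminium triflate | C[N+](C)=C1CC(C)(C)C1.[O-]S(=O)(=O)C(F)(F)F | intermediate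
5 | 3,3-dimethylcyclobutan-1-one | CC1(C)CC(=O)C1 | intermediate
6 | (R)-1-amino-2-(methoxymethyl)pyrrolidine (RAMP) | COC[C@H]1CCCN1N | starting material
7 | RAMP hydrazone of 5 | COC[C@H]1CCCN1N=C2CC(C)(C)C2 | intermediate
8 | prenyl bromide | CC(C)=CCBr | starting material
9 | lithium azaenolate of 7 | COC[C@H]1CCCN1N([Li])C2=CC(C)(C)C2 | intermediate
10 | (2S)-monoprenyl RAMP hydrazone (C=N geometry not fixed) | COC[C@H]1CCCN1N=C2CC(C)(C)[C@@H]2CC=C(C)C | intermediate
11 | lithium azaenolate of 10 | COC[C@H]1CCCN1N([Li])C2=CC(C)(C)[C@@H]2CC=C(C)C | intermediate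
12 | (2S,4S)-diprenyl RAMP hydrazone | COC[C@H]1CCCN1N=C2[C@@H](CC=C(C)C)C(C)(C)[C@@H]2CC=C(C)C | intermediate
13 | (2S,4S)-3,3-dimethyl-2,4-bis(3-methylbut-2-en-1-yl)cyclobutan-1-one | CC(C)=CC[C@@H]1C(=O)[C@@H](CC=C(C)C)C1(C)C | intermediate
14 | TMS-EBX | C[Si](C)(C)C#CI1OC(=O)c2ccccc12 | starting material
15 | lithium enolate of 13 | [Li]OC1=C(CC=C(C)C)C(C)(C)[C@@H]1CC=C(C)C | intermediate
16 | 1-ethynyl-1,2-benziodoxol-3(1H)-one | C#CI1OC(=O)c2ccccc12 | intermediate
17 | (2S,4S)-2-ethynyl-3,3-dimethyl-2,4-bis(3-methylbut-2-en-1-yl)cyclobutan-1-one | C#C[C@]1(CC=C(C)C)C(=O)[C@@H](CC=C(C)C)C1(C)C | intermediate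
18 | triethyl phosphonoacetate | CCOC(=O)CP(=O)(OCC)OCC | starting material
19 | geranyl bromide | CC(C)=CCC/C(C)=C/CBr | starting material
20 | sodium enolate of 18 | CCOC([O-])=CP(=O)(OCC)OCC.[Na+] | intermediate
21 | ethyl (4E)-2-(diethoxyphosphoryl)-5,9-dimethyldeca-4,8-dienoate | CC(C)=CCC/C(C)=C/CC(C(=O)OCC)P(=O)(OCC)OCC | intermediate
22 | ethyl 2-geranylacrylate | CC(C)=CCC/C(C)=C/CC(=C)C(=O)OCC | intermediate
23 | 2-geranylacrylic acid | CC(C)=CCC/C(C)=C/CC(=C)C(=O)O | intermediate
24 | 2-geranylacryloyl chloride | CC(C)=CCC/C(C)=C/CC(=C)C(=O)Cl | intermediate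
25 | cross-conjugated enynone (2R,4S) | CC(C)=CCC/C(C)=C/CC(=C)C(=O)C#C[C@]1(CC=C(C)C)C(=O)[C@@H](CC=C(C)C)C1(C)C | intermediate
26 | key-step precursor (2R,4S; 1E,6E) | CC(C)=CCC/C(C)=C/CC(=C)C(=O)/C=C(OC)\[C@]1(CC=C(C)C)C(=O)[C@@H](CC=C(C)C)C1(C)C | intermediate
27 | key-step product (1S,5R,7R) | CC(C)=CCC/C(C)=C/C[C@]12C[C@@H](CC=C(C)C)C(C)(C)[C@](CC=C(C)C)(C(OC)=CC1=O)C2=O | intermediate
28 | 3,4-dihydroxybenzoic acid | O=C(O)c1ccc(O)c(O)c1 | starting material
29 | TBS 3,4-bis(TBS-oxy)benzoate | CC(C)(C)[Si](C)(C)OC(=O)c1ccc(O[Si](C)(C)C(C)(C)C)c(O[Si](C)(C)C(C)(C)C)c1 | intermediate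
30 | 3,4-bis(TBS-oxy)benzoyl chloride | O=C(Cl)c1ccc(O[Si](C)(C)C(C)(C)C)c(O[Si](C)(C)C(C)(C)C)c1 | intermediate
31 | C3-lithio derivative of 27 | CC(C)=CCC/C(C)=C/C[C@]12C[C@@H](CC=C(C)C)C(C)(C)[C@](CC=C(C)C)(C(OC)=C([Li])C1=O)C2=O | intermediate
32 | C3-aroyl methyl enol ether | CC(C)=CCC/C(C)=C/C[C@]12C[C@@H](CC=C(C)C)C(C)(C)[C@](CC=C(C)C)(C(OC)=C(C(=O)c3ccc(O[Si](C)(C)C(C)(C)C)c(O[Si](C)(C)C(C)(C)C)c3)C1=O)C2=O | intermediate
33 | bis-TBS ether of the target | CC(C)=CCC/C(C)=C/C[C@]12C[C@@H](CC=C(C)C)C(C)(C)[C@](CC=C(C)C)(C(=O)C(C(=O)c3ccc(O[Si](C)(C)C(C)(C)C)c(O[Si](C)(C)C(C)(C)C)c3)=C1O)C2=O | intermediate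
34 | CNP0160101.3 | CC(C)=CCC/C(C)=C/C[C@]12C[C@@H](CC=C(C)C)C(C)(C)[C@](CC=C(C)C)(C(=O)C(C(=O)c3ccc(O)c(O)c3)=C1O)C2=O | target

**Step count**
Total: 18 steps. Longest linear sequence: 12 steps (1–6, 11–13, 16–18).

**Steps most likely to fail**

1. **Step 13.** Several things may go wrong:
   - Oxidative addition may be too slow on the crowded ring.
   - β-Hydride elimination may occur from the prenyl CH2 next to the C7–Rh bond.
   - 7-endo insertion may compete with 6-exo insertion.
   - A thermal Cope shift may occur within C3=C4–C5–CH2–CH=CMe2.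
   - The enone may polymerise.

   The fallback uses known chemistry, sets out from 13 and comes back at 27. Diazoalkane ring expansion of 13 (TMSCHN2, catalytic Sc(OTf)3, then protodesilylation) should give (2S,4R)-3,3-dimethyl-2,4-diprenylcyclopentanone F1. Either α-carbon migrates with retention because of the C2 axis. A second expansion (TMSCHN2, BF3·OEt2, −78 °C), in which the CH2 group migrates in preference to the branched carbon, should give (2S,4S)-3,3-dimethyl-2,4-diprenylcyclohexanone F2. Kinetic deprotonation with LDA on the CH2 side and alkylation with 19 give the 6-geranyl ketone F3. LDA/TMSCl then gives its trimethylsilyl enol ether F4. Effenberger cyclisation of F4 with malonyl dichloride lays the three-carbon bridge on the face away from the C7 prenyl group and gives the bicyclic trione F5. O-methylation with TMSCHN2 gives 27, which is separated from its C2-methoxy regioisomer.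

2. **Step 6.** Proton transfer between the enolate and the moist fluoride source may pass through the meso ketone and lower the enantiomeric purity. Attack at the crowded enolate carbon may be sluggish, and facial selectivity may be poor. The fallback sets out from 13 and comes back at 17. Enolate 15 is quenched at −78 °C with monomeric formaldehyde, the smallest carbon electrophile, again anti to the C7 prenyl group. This gives (2R,4S)-2-(hydroxymethyl)-3,3-dimethyl-2,4-diprenylcyclobutanone F6. Dess–Martin oxidation gives (1R,3S)-2,2-dimethyl-4-oxo-1,3-diprenylcyclobutane-1-carbaldehyde F7. Lithiated TMSCHN2 at −78 °C, which is selective for the aldehyde, then converts F7 into 17 by the Colvin rearrangement.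

3. **Step 12.** Methanol may stay on the methylene ketone. Methoxide may open the cyclobutanone by attack at C9 with loss of the C5 carbanion. E/Z equilibration may be incomplete. The fallback sets out from 25 and comes back at 26, and it masks the enone first. Thiophenol (1 equiv, catalytic Et3N, −78 → 0 °C) should add to the less hindered methylene ketone to give the β-phenylsulfanyl ynone F8. Methanol in excess can then be added to the alkyne (PBu3) to give the methoxy enone sulfide F9. NaIO4 gives the sulfoxide F10. Thermal syn elimination of F10 (toluene, CaCO3, 80 °C) restores the C1=C8 alkene of 26.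

**Further compounds**
F1 | step 13 | (2S,4R)-3,3-dimethyl-2,4-bis(3-methylbut-2-en-1-yl)cyclopentan-1-one | O=C1C[C@@H](CC=C(C)C)C(C)(C)[C@@H]1CC=C(C)C
F2 | step 13 | (2S,4S)-3,3-dimethyl-2,4-bis(3-methylbut-2-en-1-yl)cyclohexan-1-one | O=C1CC[C@@H](CC=C(C)C)C(C)(C)[C@@H]1CC=C(C)C
F3 | step 13 | 6-[(2E)-3,7-dimethylocta-2,6-dien-1-yl]-3,3-dimethyl-2,4-bis(3-methylbut-2-en-1-yl)cyclohexan-1-one (C7 fixed, C1 and C5 epimer mixtures) | CC(C)=CCC/C(C)=C/CC1C[C@@H](CC=C(C)C)C(C)(C)C(CC=C(C)C)C1=O
F4 | step 13 | trimethylsilyl enol ether of F3 (C1=C9) | CC(C)=CCC/C(C)=C/CC1=C(O[Si](C)(C)C)C(CC=C(C)C)C(C)(C)[C@H](CC=C(C)C)C1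
F5 | step 13 | (1S,5R,7R)-1-geranyl-6,6-dimethyl-5,7-diprenylbicyclo[3.3.1]nonane-2,4,9-trione | CC(C)=CCC/C(C)=C/C[C@]12C[C@@H](CC=C(C)C)C(C)(C)[C@](CC=C(C)C)(C(=O)CC1=O)C2=O
F6 | step 6 | (2R,4S)-2-(hydroxymethyl)-3,3-dimethyl-2,4-bis(3-methylbut-2-en-1-yl)cyclobutan-1-one | OC[C@]1(CC=C(C)C)C(=O)[C@@H](CC=C(C)C)C1(C)C
F7 | step 6 | (1R,3S)-2,2-dimethyl-1,3-bis(3-methylbut-2-en-1-yl)-4-oxocyclobutane-1-carbaldehyde | O=C[C@]1(CC=C(C)C)C(=O)[C@@H](CC=C(C)C)C1(C)C
F8 | step 12 | thiophenol adduct of 25 at C8 (C1 epimers) | CC(C)=CCC/C(C)=C/CC(CSc2ccccc2)C(=O)C#C[C@]1(CC=C(C)C)C(=O)[C@@H](CC=C(C)C)C1(C)C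
F9 | step 12 | (E)-C4-methoxy enone sulfide | CC(C)=CCC/C(C)=C/CC(CSc2ccccc2)C(=O)/C=C(OC)\[C@]1(CC=C(C)C)C(=O)[C@@H](CC=C(C)C)C1(C)C
F10 | step 12 | sulfoxide of F9 | CC(C)=CCC/C(C)=C/CC(CS(=O)c2ccccc2)C(=O)/C=C(OC)\[C@]1(CC=C(C)C)C(=O)[C@@H](CC=C(C)C)C1(C)C
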